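Wednesday's flask cannot be a plain conversion of starting material into target running to its end, because its rate, counted as a fraction of the charge, fell from 0.0118 /min in the second interval to 0.00173 /min in the last, while the target stood at 24.7 % of the charge.

| flask | starting material | time |
|---|---|---|
| Wednesday's | 0.800 M |  |
| Saturday's | 0.400 M |  |
| Monday's | 1.60 M |  |
| Thursday's | 0.800 M | 150 min |

- Wednesday's run (time / min: [target] / M): 7.4: 0.0548; 15: 0.1268; 22: 0.1646; 30: 0.1881; 37: 0.1978
- Saturday's run (time / min: [target] / M): 7.4: 0.0231; 15: 0.0517; 22: 0.0640; 30: 0.0701; 37: 0.0733
- Monday's run (time / min: [target] / M): 7.4: 0.1219; 15: 0.2864; 22: 0.3929; 30: 0.4578; 37: 0.4876

(readings scatter by 0.002 M)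

1. the power of [starting material] that the first rate follows, about the charge of the Wednesday's run; measure it at two percent of starting material made into target (one fixed amount of target, the same in the runs compared)
2. target in the Thursday's run at 150 min, as a share of the starting material charged

- Overall: starting material -> target.
- Constant volume, constant temperature.
- What is held in complexes is read along with the free species.
- An order is taken over about fifteen percent of the charge, up and down.

So I built the flask up, taking Thursday's as a repeat of Wednesday's with a longer clock. With the main step alone, first order at that second-interval rate, the target would reach 83.1 % of the charge by 150 min. The next addition was a fading rate, and dividing the rate by its own rate of fall removes time from the reckoning. From the last two intervals, 0.00367 /min and then 0.00173 /min, I read the fractional fall of the rate per minute, which I call the fade, 0.100 /min. If the fade held, the target still to come was the present rate over the fade; brought forward to 37 min, the rate is 0.00122 /min, so my estimate of the tail is 1.22 % of the charge and of the final share 25.9 %, which is 57 percentage points lower than the main step alone. On that fade, hardly any of that tail remained unmade at 150 min. The rest of the flask, the lag in which the interval rate rose from 0.00926 /min to 0.0118 /min, came before the last reading, and the target made during it is counted in that reading. The fade itself rests on differences of readings, but the tail it sets is 4.87 times the scatter of one reading, as a share of the charge.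

The forecast gave 26.2 %, a little above my share, and an order of 0.75, with the words “Extrapolating the decay gives a plateau near 0.21 M, or about 26%.”

The flask gave 25.4 % for Thursday's run at 150 min, 0.50 points under my reckoning, and an order of 0.79.

    2 starting material ⇌ intermediate + starting material (0.6960 /M/min, 0.2160 /M/min)
    intermediate → target (0.1392 /min)
    2 starting material ⇌ idle substrate dimer, settled at all times (7.480 /M)
    starting material → decomposed substrate (0.2100 /min)

The step of starting material to decomposed substrate moves the readings by 81 times the scatter, as a root mean square. I then carried Wednesday's fade to Monday's run, whose last interval gives 0.00266 /min, brought forward to 0.00187 /min at 37 min, so a tail of 1.87 % and a final share of 32.3 %. Running that tail backwards put a quarter of Monday's charge at 23.3 min, and Monday's run came to that quarter at 22.7 min.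

The earlier runs and the new flask were computed for substances that don't exist.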